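Numbering (used for all compounds, also the monocyclic ones): C1 prenyl bridgehead, C2–C3–C4 enolised dione with the aroyl on C3, C5 lavandulyl bridgehead, C6 CH2, C7 CH–prenyl, C8 CMe2, C9 bridging ketone.
Retrosynthesis: cut C3–C(aroyl) and C1–prenyl (late lithiations), then C1–C8, which returns the bicyclo[3.3.1]nonane to a cyclopentanol (C5–C6–C7–C8–C9) cis-fused to a cyclohexenone (C5–C9–C1–C2–C3–C4); then C1–C9 (vinylogous aldol), C5–CH2 of lavandulyl, C5–C4 (acylation), and last the C8 methyl and the C7 side chain on 2-methylcyclopentenone.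
Enabling feature: C9 is a ketone flanked by both bridgeheads and C8 is a quaternary carbon bonded to C1, so C1–C8 can arise by a 1,2-shift of C8 from a C9 carbinol onto an electrophilic C1.
Forward: the cyclopentane is there from the start; the enone ring is closed onto C9; the shift enlarges the cyclopentane and gives the bicyclo[3.3.1]nonane; C1 and C3 are then substituted and the enol and phenol unmasked.
Stereochemistry: C7 from a copper-catalysed enantioselective conjugate addition; C5 from alkylation anti to the C7 prenyl; the lavandulyl centre from (R)-lavandulol; C1 is dictated by the bridged framework during the shift.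

Key step: step 9

Assumption: the trione of the target is drawn as one of its rapidly interconverting enol tautomers, and the ligand enantiomer named in step 1 is taken to give (R)-5 (its mirror image is used if the sense of induction is the opposite).

Step 1
Reactants: 1 2-methylcyclopent-2-en-1-one; 2 4-bromo-2-methylbut-1-ene
Product: 5 (R)-2,2-dimethyl-3-(3-methylbut-3-en-1-yl)cyclopentan-1-one, via Grignard reagent 3 (not isolated), via magnesium enolate 4 (not isolated)
Conditions: 2, Mg, Et2O, 35 °C; then 1, CuBr·SMe2 (5 mol %), (R)-1-[(S)-2-(diphenylphosphino)ferrocenyl]ethyldicyclohexylphosphine (6 mol %), t-BuOMe, −78 °C; then MeI, DMPU, −78 → 0 °C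
Reagents that add atoms: iodomethane, IC
Why: Copper-catalysed enantioselective conjugate addition of a primary alkyl Grignard reagent to the α-methyl cyclopentenone (Josiphos-type ligand) sets C7 under catalyst control, and the regiodefined magnesium enolate is C-methylated to give the quaternary C8; a non-allylic Grignard reagent is used because a prenyl Grignard reagent would add 1,2 and with allyl transposition.

Step 2
Reactants: 5 (R)-2,2-dimethyl-3-(3-methylbut-3-en-1-yl)cyclopentan-1-one
Product: 6 (S)-2,2-dimethyl-3-(3-methylbut-2-en-1-yl)cyclopentan-1-one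
Conditions: chloro[N,N′-bis(3,5-di-tert-butylsalicylidene)cyclohexane-1,2-diaminato]cobalt (3 mol %), PhSiH3 (6 mol %), benzene, 22 °C
Reagents that add atoms: none
Why: Cobalt–salen hydrogen-atom-transfer alkene isomerisation moves the 1,1-disubstituted terminal alkene by one position to the more stable trisubstituted alkene, which makes the C7 prenyl group without touching the ketone or the stereocentre (the descriptor changes from R to S only because the priorities change).

Step 3
Reactants: 7 methyl (E)-3-methoxybut-2-enoate
Product: 8 (E)-3-methoxybut-2-enoic acid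
Conditions: NaOH, MeOH/H2O, 22 → 50 °C; then HCl to pH 3, 0 °C
Reagents that add atoms: sodium hydroxide, [Na+].[OH-]
Why: Ester saponification by acyl–oxygen cleavage, the β-methoxy enoate being stable to base and to a brief cold acidification.

Step 4
Reactants: 8 (E)-3-methoxybut-2-enoic acid
Product: 9 (E)-3-methoxybut-2-enoyl chloride
Conditions: (COCl)2, DMF (cat.), CH2Cl2, 0 → 22 °C; evaporation, used crude
Reagents that add atoms: oxalyl chloride, O=C(Cl)C(=O)Cl
Why: Acid chloride formation through the Vilsmeier-type chloroiminium species, a standard preparation of β-alkoxy acryloyl chlorides.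

Step 5
Reactants: 6 (S)-2,2-dimethyl-3-(3-methylbut-2-en-1-yl)cyclopentan-1-one; 9 (E)-3-methoxybut-2-enoyl chloride
Product: 11 (3R)-5-[(E)-3-methoxybut-2-enoyl]-2,2-dimethyl-3-(3-methylbut-2-en-1-yl)cyclopentan-1-one (C5 epimers plus enol form), via lithium enolate 10 (not isolated)
Conditions: LiN(SiMe3)2 (2.1 equiv), toluene/THF, −78 → 0 °C; then 9 (1.3 equiv), 0 °C; aq. NH4Cl
Reagents that add atoms: none
Why: Claisen-type C-acylation of the only possible enolate of 6 (C8 is quaternary) by an acid chloride in a weakly coordinating solvent, the second equivalent of base taking up the acidic β-diketone proton so that the product does not quench the enolate.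

Step 6
Reactants: 12 (R)-lavandulol
Product: 13 (R)-lavandulyl iodide, (2R)-1-iodo-5-methyl-2-(prop-1-en-2-yl)hex-4-ene
Conditions: PPh3, I2, imidazole, CH2Cl2, 0 → 22 °C
Reagents that add atoms: iodine, [I][I]
Why: Appel-type iodination by SN2 displacement at the primary carbinol carbon under near-neutral conditions, which leaves the adjacent stereocentre and both alkenes untouched.

Step 7
Reactants: 11 (3R)-5-[(E)-3-methoxybut-2-enoyl]-2,2-dimethyl-3-(3-methylbut-2-en-1-yl)cyclopentan-1-one; 13 (R)-lavandulyl iodide
Product: 14 (3R,5R)-5-[(E)-3-methoxybut-2-enoyl]-2,2-dimethyl-3-(3-methylbut-2-en-1-yl)-5-[(2S)-5-methyl-2-(prop-1-en-2-yl)hex-4-en-1-yl]cyclopentan-1-one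
Conditions: K2CO3 (2 equiv), 13 (1.5 equiv), acetone, 56 °C
Reagents that add atoms: none
Why: C-alkylation of the stabilised 2-acylcyclopentanone enolate by SN2 at the primary iodide creates the quaternary C5, the electrophile should approach the planar enolate on the face away from the C7 prenyl group so that lavandulyl ends trans and the acyl carbon C4 cis to that prenyl (the relation the 7-endo bicycle needs), and the weak non-nucleophilic base spares the cleavage-prone 2,2-disubstituted 1,3-diketone.

Step 8
Reactants: 14 quaternary diketone (3R,5R)-5-[(E)-3-methoxybut-2-enoyl]-2,2-dimethyl-3-prenyl-5-lavandulylcyclopentan-1-one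
Product: 16 cis-fused hydroxy enol ether (C9 tertiary alcohol; C2 methyl enol ether; C4 ketone; C5 lavandulyl; C7 prenyl; C8 gem-dimethyl), via lithium dienolate 15 (not isolated)
Conditions: LiN(i-Pr)2 (LDA, 1.3 equiv), THF, −78 → −40 °C; AcOH, −78 °C
Reagents that add atoms: none
Why: With C5 and C8 quaternary the only acidic hydrogens are those of the methyl on the enol ether carbon, so γ-deprotonation gives the extended enolate whose terminal carbon C1 adds to the C9 ketone in an intramolecular vinylogous aldol reaction (6-exo-trig; attack through the α-carbon would give a four-membered ring), and because the nucleophile is tethered through C4 it reaches C9 only from the face that C4 occupies, which gives the cis ring fusion and fixes the methyl enol ether at C2.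

Step 9
Reactants: 16 cis-fused hydroxy enol ether (cyclopentanol C5–C6–C7–C8–C9 fused to the enone ring C5–C9–C1–C2–C3–C4)
Product: 18 2-methoxy-8,8-dimethyl-7-prenyl-5-lavandulylbicyclo[3.3.1]non-2-ene-4,9-dione (C1–H), via allylic λ3-iodane 17 (not isolated)
Conditions: PhI(OAc)2 (2 equiv), KOH (6 equiv), MeOH, 0 → 22 °C
Reagents that add atoms: none
Why: Methanolic KOH forms the C9 alkoxide and, reversibly, the extended enolate by removing a C1 proton (C5 is quaternary, so C1 carries the only enolisable hydrogens), and PhI(OMe)2 made in the flask is taken up on carbon to give the allylic λ3-iodane 17 (at C1 directly or after allylic shift from C3). Loss of iodobenzene leaves C1 as the electron-poor end of a 2-methoxyallyl cation, to which the C9–C8 bond shifts while the alkoxide collapses to the C9 ketone; this is a semipinacol (oxidative 1,2-alkyl shift) ring expansion, the closest known reaction being the PhI(OAc)2/KOH/MeOH ring expansion of tertiary-hydroxy cyclohexane-1,3-dione enol ethers fused to cyclopentanes. The new six-membered ring C1–C8–C7–C6–C5–C9 is closed not by an exo or endo cyclisation but by the shift itself, which forms C1–C8 as C8–C9 breaks and so turns the fused 5/6 system into the bicyclo[3.3.1]nonane. The one new stereocentre, C1, is set by the framework: C8 stays bonded to C7 and can bridge to C1 only across the face of the enone ring on which it already sits in the cis-fused bicycle, so C1 follows from C5. The step needs migration of C8 rather than of C5 (ring contraction) or attack of the C9 oxygen on C1 (epoxide): C8 is exocyclic to the enone ring, fully alkylated and can stand antiperiplanar to the departing iodine, whereas the C9–C5 bond is endocyclic, lies near the nodal plane of the developing p orbital at C1 and carries the electron-withdrawing C4 carbonyl. The product has no enolisable hydrogen left, so further oxidation is not expected.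

Step 10
Reactants: 18 2-methoxy-8,8-dimethyl-7-prenyl-5-lavandulylbicyclo[3.3.1]non-2-ene-4,9-dione; 19 prenyl bromide (1-bromo-3-methylbut-2-ene)
Product: 21 2-methoxy-8,8-dimethyl-1,7-diprenyl-5-lavandulylbicyclo[3.3.1]non-2-ene-4,9-dione, via bridgehead lithium compound 20 (not isolated)
Conditions: LDA (2 equiv), THF, −78 °C; then 19 (3 equiv), −78 → −20 °C
Reagents that add atoms: none
Why: Bridgehead lithiation–alkylation, a known reaction of bicyclo[3.3.1]nonane-2,4,9-trione methyl enol ethers: LDA should remove the C1 hydrogen flanked by the C9 ketone and the methoxy-bearing C2, and the pyramidal bridgehead carbanion is alkylated by the allylic bromide with retention because the cage allows no inversion, whereas a vinylic C3 anion does not alkylate without copper and can be re-protonated by diisopropylamine.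

Step 11
Reactants: 22 vanillic acid
Product: 23 tert-butyldimethylsilyl 4-(tert-butyldimethylsilyloxy)-3-methoxybenzoate
Conditions: TBSCl (2.3 equiv), imidazole, DMF, 22 °C
Reagents that add atoms: tert-butylchlorodimethylsilane, CC(C)(C)[Si](C)(C)Cl
Why: Silylation of phenol and carboxylic acid with a silyl chloride and imidazole gives the silyl ether and silyl ester in one operation.

Step 12
Reactants: 23 tert-butyldimethylsilyl 4-(tert-butyldimethylsilyloxy)-3-methoxybenzoate
Product: 24 4-(tert-butyldimethylsilyloxy)-3-methoxybenzoyl chloride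
Conditions: (COCl)2, DMF (cat.), CH2Cl2, 0 → 22 °C; evaporation, used crude
Reagents that add atoms: oxalyl chloride, O=C(Cl)C(=O)Cl
Why: Oxalyl chloride with catalytic DMF converts a silyl ester directly into the acid chloride under neutral conditions (chloride takes the silyl group), so the aryl silyl ether is kept.

Step 13
Reactants: 21 2-methoxy-8,8-dimethyl-1,7-diprenyl-5-lavandulylbicyclo[3.3.1]non-2-ene-4,9-dione; 24 4-(tert-butyldimethylsilyloxy)-3-methoxybenzoyl chloride
Product: 26 3-[4-(tert-butyldimethylsilyloxy)-3-methoxybenzoyl]-2-methoxy-8,8-dimethyl-1,7-diprenyl-5-lavandulylbicyclo[3.3.1]non-2-ene-4,9-dione, via C3 vinyllithium 25 (not isolated)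
Conditions: lithium 2,2,6,6-tetramethylpiperidide (3 equiv), THF, −78 °C; then 24 (4 equiv), −78 → −40 °C
Reagents that add atoms: none
Why: Directed vinylic lithiation–acylation: with both bridgeheads quaternary the C3 hydrogen between the C4 carbonyl and the C2 methoxy group is the only acidic one, the hindered amide removes it without adding to the carbonyls, and the vinyllithium is acylated by the aroyl chloride while the aryl silyl ether is inert at −78 °C.

Step 14
Reactants: 26 silyl-protected 3-aroyl methyl enol ether
Product: 27 target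
Conditions: LiOH·H2O, 1,4-dioxane/H2O, 90 °C, argon; then 1 M HCl to pH 4, 0 °C, immediate extraction
Reagents that add atoms: lithium hydroxide, [Li+].[OH-]
Why: Hydroxide adds to C2 of the acyl-activated vinylogous ester and expels methoxide (addition–elimination) and also cleaves the electron-poor aryl silyl ether at silicon, while the aryl methyl ether, the alkenes and all four stereocentres are inert to base; the acidification is kept cold and brief because acid can cyclise such enols onto the side-chain alkenes.

Compound list
1 | 2-methylcyclopent-2-en-1-one | CC1=CCCC1=O | starting material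
2 | 4-bromo-2-methylbut-1-ene | C=C(C)CCBr | starting material
3 | (3-methylbut-3-en-1-yl)magnesium bromide | C=C(C)CC[Mg]Br | intermediate
4 | bromomagnesium (R)-2-methyl-3-(3-methylbut-3-en-1-yl)cyclopent-1-en-1-olate | Br[Mg]OC1=C(C)[C@H](CCC(C)=C)CC1 | intermediate
5 | (R)-2,2-dimethyl-3-(3-methylbut-3-en-1-yl)cyclopentan-1-one | O=C1CC[C@@H](CCC(C)=C)C1(C)C | intermediate
6 | (S)-2,2-dimethyl-3-(3-methylbut-2-en-1-yl)cyclopentan-1-one | O=C1CC[C@@H](CC=C(C)C)C1(C)C | intermediate
7 | methyl (E)-3-methoxybut-2-enoate | COC(=O)/C=C(/OC)C | starting material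
8 | (E)-3-methoxybut-2-enoic acid | OC(=O)/C=C(/OC)C | intermediate
9 | (E)-3-methoxybut-2-enoyl chloride | ClC(=O)/C=C(/OC)C | intermediate
10 | lithium (R)-5,5-dimethyl-4-(3-methylbut-2-en-1-yl)cyclopent-1-en-1-olate | [Li]OC1=CC[C@@H](CC=C(C)C)C1(C)C | intermediate
11 | (3R)-5-[(E)-3-methoxybut-2-enoyl]-2,2-dimethyl-3-(3-methylbut-2-en-1-yl)cyclopentan-1-one (C5 epimers, largely enolised) | O=C1C(C(=O)/C=C(/OC)C)C[C@@H](CC=C(C)C)C1(C)C | intermediate
12 | (R)-lavandulol, (2R)-5-methyl-2-(prop-1-en-2-yl)hex-4-en-1-ol | C=C(C)[C@@H](CC=C(C)C)CO | starting material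
13 | (R)-lavandulyl iodide, (2R)-1-iodo-5-methyl-2-(prop-1-en-2-yl)hex-4-ene | C=C(C)[C@@H](CC=C(C)C)CI | intermediate
14 | (3R,5R)-5-[(E)-3-methoxybut-2-enoyl]-2,2-dimethyl-3-(3-methylbut-2-en-1-yl)-5-[(2S)-5-methyl-2-(prop-1-en-2-yl)hex-4-en-1-yl]cyclopentan-1-one (lavandulyl trans, acyl cis to the prenyl) | C=C(C)[C@@H](CC=C(C)C)C[C@]1(C(=O)/C=C(/OC)C)C[C@@H](CC=C(C)C)C(C)(C)C1=O | intermediate
15 | lithium dienolate of 14 (C4 O-lithium, C3=C4 and C1=C2 double bonds) | C=C(C)[C@@H](CC=C(C)C)C[C@]1(C(O[Li])=CC(OC)=C)C[C@@H](CC=C(C)C)C(C)(C)C1=O | intermediate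
16 | 7a-hydroxy-6-methoxy-1,1-dimethyl-2-(3-methylbut-2-en-1-yl)-3a-[(2S)-5-methyl-2-(prop-1-en-2-yl)hex-4-en-1-yl]-1,2,3,3a,7,7a-hexahydro-4H-inden-4-one (cis-fused; C9–OH and lavandulyl cis to each other and trans to the C7 prenyl; absolute configuration as in the SMILES) | C=C(C)[C@@H](CC=C(C)C)C[C@@]12C[C@@H](CC=C(C)C)C(C)(C)[C@@]2(O)CC(OC)=CC1=O | intermediate
17 | C1-[methoxy(phenyl)-λ3-iodanyl] derivative of 16 (C1 configuration undefined) | C=C(C)[C@@H](CC=C(C)C)C[C@@]12C[C@@H](CC=C(C)C)C(C)(C)[C@@]2(O)C(I(OC)c3ccccc3)C(OC)=CC1=O | intermediate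
18 | 2-methoxy-8,8-dimethyl-7-(3-methylbut-2-en-1-yl)-5-[(2S)-5-methyl-2-(prop-1-en-2-yl)hex-4-en-1-yl]bicyclo[3.3.1]non-2-ene-4,9-dione (C1–H; C7 prenyl endo, on the side of the C2–C4 bridge; absolute configuration as in the SMILES) | C=C(C)[C@@H](CC=C(C)C)C[C@@]12C[C@@H](CC=C(C)C)C(C)(C)[C@@H](C(OC)=CC1=O)C2=O | intermediate
19 | prenyl bromide, 1-bromo-3-methylbut-2-ene | CC(C)=CCBr | starting material
20 | C1 bridgehead lithium derivative of 18 | C=C(C)[C@@H](CC=C(C)C)C[C@@]12C[C@@H](CC=C(C)C)C(C)(C)[C@@]([Li])(C(OC)=CC1=O)C2=O | intermediate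
21 | 2-methoxy-8,8-dimethyl-1,7-bis(3-methylbut-2-en-1-yl)-5-[(2S)-5-methyl-2-(prop-1-en-2-yl)hex-4-en-1-yl]bicyclo[3.3.1]non-2-ene-4,9-dione (configuration as in the SMILES) | C=C(C)[C@@H](CC=C(C)C)C[C@@]12C[C@@H](CC=C(C)C)C(C)(C)[C@@](CC=C(C)C)(C(OC)=CC1=O)C2=O | intermediate
22 | vanillic acid, 4-hydroxy-3-methoxybenzoic acid | COc1cc(C(=O)O)ccc1O | starting material
23 | tert-butyldimethylsilyl 4-(tert-butyldimethylsilyloxy)-3-methoxybenzoate | COc1cc(C(=O)O[Si](C)(C)C(C)(C)C)ccc1O[Si](C)(C)C(C)(C)C | intermediate
24 | 4-(tert-butyldimethylsilyloxy)-3-methoxybenzoyl chloride | COc1cc(C(=O)Cl)ccc1O[Si](C)(C)C(C)(C)C | intermediate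
25 | C3 vinyllithium derivative of 21 | C=C(C)[C@@H](CC=C(C)C)C[C@@]12C[C@@H](CC=C(C)C)C(C)(C)[C@@](CC=C(C)C)(C(OC)=C([Li])C1=O)C2=O | intermediate
26 | 3-[4-(tert-butyldimethylsilyloxy)-3-methoxybenzoyl] derivative of 21 | C=C(C)[C@@H](CC=C(C)C)C[C@@]12C[C@@H](CC=C(C)C)C(C)(C)[C@@](CC=C(C)C)(C(OC)=C(C(=O)c3ccc(O[Si](C)(C)C(C)(C)C)c(OC)c3)C1=O)C2=O | intermediate
27 | target | C=C(C)[C@@H](CC=C(C)C)C[C@@]12C[C@@H](CC=C(C)C)C(C)(C)[C@@](CC=C(C)C)(C(=O)C(C(=O)c3ccc(O)c(OC)c3)=C1O)C2=O | target

Total step count: 14 (steps 3–4, 6 and 11–12 are side branches).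
Longest linear sequence: 9 steps (1, 2, 5, 7, 8, 9, 10, 13, 14) from 2-methylcyclopent-2-en-1-one.

Steps most likely to fail, riskiest first

Step 8. The ring closure is reversible and has no anionic sink, so the crowded C9 aldolate may reopen by retro-aldol reaction or fragment across C5–C9 on warming instead of persisting until the quench. The fallback sets out from 14 and returns at 16. The methyl enol ether of 14 is hydrolysed with dilute HCl in THF (0 → 22 °C) to the triketone F1. LDA (2.2 equiv, THF, −78 → 0 °C) forms the dianion of the side-chain 1,3-diketone, whose terminal carbon adds to C9; proton transfer to the cyclic diketonate then holds the ring closed and gives the cis-fused hydroxy dione F2. Me3SiCHN2 in MeOH/toluene methylates the enol at the less hindered C2 oxygen (C4 is shielded by the quaternary C5) to give 16, a minor C4-O-methyl isomer being removed by chromatography.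

Step 9. The trivalent-iodine adduct may be intercepted before the shift (methoxide or the C9 oxygen attacking C1), or the base may open the carbinol by retro-aldol cleavage faster than oxidation. The fallback sets out from 16 and returns at 18; it separates the activation of C1 from the shift and takes both out of basic methanol. Me3SiOTf/Et3N (CH2Cl2, −78 → 0 °C) converts 16 into the C9-O-silylated silyl dienol ether F3. N-Bromosuccinimide (THF, −78 °C) brominates its terminal carbon C1 and gives the allylic bromide F4. AgOTf with 2,6-di-tert-butyl-4-methylpyridine (CH2Cl2, −40 → 0 °C) abstracts bromide and triggers the same shift of C8 from C9 to C1 (silver-promoted semipinacol rearrangement of a β-silyloxy allylic halide); loss of the silyl group gives 18.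

Step 7. SN2 displacement at the β-branched primary iodide is slow, so O-alkylation of the delocalised enolate may compete and long reaction times may erode the facial selectivity. The fallback sets out from 6 and returns at 14; it uses a more nucleophilic, reliably C-alkylating β-keto amide enolate and completes the acyl chain afterwards. The lithium enolate of 6 (LiN(SiMe3)2, THF, −78 °C) is C-acylated with N-methoxy-N-methylcarbamoyl chloride to the β-keto amide F5. NaH/DMF and 13 (22 → 50 °C) give the quaternary amide F6, lavandulyl again entering anti to the C7 prenyl. CH3C≡CMgBr (THF, 0 °C) adds once to the N-methoxy-N-methyl amide, the C9 ketone being shielded by two quaternary neighbours, and gives the ynone F7. PMe3-catalysed conjugate addition of methanol (CH2Cl2, 22 °C) gives the (E)-β-methoxy enone 14.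

Further compounds
F1 | step 8 | (3R,5R)-5-(3-oxobutanoyl)-2,2-dimethyl-3-prenyl-5-lavandulylcyclopentan-1-one (triketone) | C=C(C)[C@@H](CC=C(C)C)C[C@]1(C(=O)CC(C)=O)C[C@@H](CC=C(C)C)C(C)(C)C1=O
F2 | step 8 | cis-fused hydroxy dione (C9 carbinol; C2/C4 dione as its enol; otherwise as 16) | C=C(C)[C@@H](CC=C(C)C)C[C@@]12C[C@@H](CC=C(C)C)C(C)(C)[C@@]2(O)CC(=O)C=C1O
F3 | step 9 | C9-O-trimethylsilyl C4-O-trimethylsilyl dienol ether of 16 (C1=C2 and C3=C4 double bonds) | C=C(C)[C@@H](CC=C(C)C)C[C@@]12C[C@@H](CC=C(C)C)C(C)(C)[C@@]2(O[Si](C)(C)C)C=C(OC)C=C1O[Si](C)(C)C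
F4 | step 9 | C1-bromo C9-O-trimethylsilyl derivative of 16 (C1 configuration undefined) | C=C(C)[C@@H](CC=C(C)C)C[C@@]12C[C@@H](CC=C(C)C)C(C)(C)[C@@]2(O[Si](C)(C)C)C(Br)C(OC)=CC1=O
F5 | step 7 | (4R)-N-methoxy-N,3,3-trimethyl-4-(3-methylbut-2-en-1-yl)-2-oxocyclopentane-1-carboxamide (C1 epimers) | CON(C)C(=O)C1C[C@@H](CC=C(C)C)C(C)(C)C1=O
F6 | step 7 | quaternary β-keto amide: F5 carrying the lavandulyl group on the amide-bearing carbon, trans to the prenyl | C=C(C)[C@@H](CC=C(C)C)C[C@]1(C(=O)N(C)OC)C[C@@H](CC=C(C)C)C(C)(C)C1=O
F7 | step 7 | 5-(but-2-ynoyl)-2,2-dimethyl-3-prenyl-5-lavandulylcyclopentan-1-one (ynone, configuration as 14) | C=C(C)[C@@H](CC=C(C)C)C[C@]1(C(=O)C#CC)C[C@@H](CC=C(C)C)C(C)(C)C1=O
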